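The route rests on cutting the bond between quaternary C4 of the guaiane and benzylic C9′, which splits the target into a diformylphloroglucinol-derived o-quinone methide and (−)-α-gurjunene. The key step exploits the array of quaternary C4, the C5=C6 alkene in the seven-membered ring and the 2-hydroxyprop-2-yl group on C7: this is the water-trapped homoallyl cation of a C4=C5 alkene flanked by a C6–C7–C11 gem-dimethylcyclopropane. In one operation the quinone methide alkylates C4, the C6–C11 bond opens, the alkene shifts to C5=C6 and water caps C11. The precursor is the unprotected quinone methide, made in the same flask from the dialdehyde and isovaleraldehyde, plus the intact sesquiterpene.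

Key step: step 2

Remark on the chemistry: the terpene is numbered as a guaiane (C1 and C5 ring fusion, methyl-bearing C4 and C10, C11 the gem-dimethyl carbon) and the benzylic carbon is C9′. Commercial (−)-α-gurjunene is assumed to be the (1R,6S,7R,10R) enantiomer, which already holds C1, C7 and C10 of the target.

Step 1
Reactants: 1 phloroglucinol (benzene-1,3,5-triol); 2 N,N-dimethylformamide
Product: 4 2,4-diformylphloroglucinol, via bis(iminium) dichloride 3 (not isolated)
Conditions: POCl3 (2.2 equiv), 2 (2.2 equiv), 1,4-dioxane, 0 °C to rt; then H2O, 0 °C to rt
Reagents that add atoms: water, O
Why: Vilsmeier–Haack formylation, in which the chloroiminium ion made from 2 and POCl3 substitutes the strongly activated triol twice, the two iminium groups of 3 deactivate the ring against a third substitution at this stoichiometry, and aqueous hydrolysis releases the two aldehydes of 4, which should precipitate; no stereocentre is formed.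

Step 2
Reactants: 4 2,4-diformylphloroglucinol; 5 isovaleraldehyde (3-methylbutanal); 6 (−)-α-gurjunene (6,11-cycloguai-4-ene: C4=C5 tetrasubstituted alkene, cis-fused C6–C7–C11 gem-dimethylcyclopropane on the face of the seven-membered ring that carries H-1, H-1 and H-10 cis)
Product: 9 (−)-macrocarpal D, via quinone methide 7 (not isolated), via chroman 8 (not isolated)
Conditions: NaOAc (0.5 equiv), AcOH (0.5 equiv), (CF3)2CHOH/H2O 3:1, argon, 40 °C, slow addition of 5 (1.5 equiv), 6 (2 equiv); then 55 °C
Reagents that add atoms: water, O
Why: Proposed new method: acetate-buffered Knoevenagel condensation of 5 at the only free ring carbon of 4 should give quinone methide 7 (water adds to it only reversibly), whose exocyclic carbon C9′ is attacked by C4 of the tetrasubstituted alkene of 6 to leave a C5 cation that is tertiary, cyclopropyl-stabilised and paired with a vinylogous-acid phenoxide; the C6–C11 bond, nearly parallel to the empty orbital at C5, then breaks to the tertiary C11 cation as the C5=C6 alkene forms, and water caps C11 as the carbinol. The nearest precedent in reaction type is the one-pot condensation of an aldehyde with diformylphloroglucinol in water-containing media with interception of the quinone methide by a terpene double bond, ending either in a [4+2] chroman or in conjugate addition with skeletal cation rearrangement, together with the Brønsted-acid ring opening of sesquiterpene vinylcyclopropanes to guaia-5-enes; the step proposed here puts a carbon electrophile in the place of that proton. No ring of 9 is formed; the one ring that can close, the dihydropyran of chroman 8, arises when the phenoxide oxygen bonds to C5 (six-membered, formal hetero-[4+2] across C4=C5 on the H-1 face) and, being a tertiary cyclopropylcarbinyl ether of an acidic phenol, should re-ionise in the warm ionising medium and drain into 9. C4 (R) is set by approach of 7 to the cyclopentene face that carries H-1, opposite C10 and its methyl group, and C9′ (R) by an extended transition state in which the arene points away from C5, the isobutyl chain lies under the five-membered ring and only the C9′ hydrogen faces the gem-dimethylcyclopropane; C1, C7 and C10 are untouched, C6 turns sp2 and C11 carries two methyl groups. The step needs attack at C4 and not C5 (secured by cyclopropyl stabilisation of the C5 cation), cleavage of C6–C11 and not C6–C7 (tertiary C11 and better orbital overlap), hydration and not proton loss at C11 (water-rich medium), and the face and C9′ selectivities named above, which rest on substrate control alone, so incomplete selectivity at C9′ is the foreseeable weakness and would be corrected by chromatography.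

Compound list
1 | phloroglucinol (benzene-1,3,5-triol) | Oc1cc(O)cc(O)c1 | starting material
2 | N,N-dimethylformamide | CN(C)C=O | starting material
3 | bis(iminium) dichloride: phloroglucinol ring bearing CH=N+(CH3)2 groups on C2 and C4, two chloride counter-ions | C[N+](C)=Cc1c(O)cc(O)c(C=[N+](C)C)c1O.[Cl-].[Cl-] | intermediate
4 | 2,4-diformylphloroglucinol (2,4,6-trihydroxybenzene-1,3-dicarbaldehyde) | O=Cc1c(O)cc(O)c(C=O)c1O | intermediate
5 | isovaleraldehyde (3-methylbutanal) | CC(C)CC=O | starting material
6 | (−)-α-gurjunene, (1R,6S,7R,10R)-6,11-cycloguai-4-ene | C[C@@H]1CC[C@@H]2[C@H](C3=C(C)CC[C@H]13)C2(C)C | starting material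
7 | o-quinone methide, 2,4-diformyl-3,5-dihydroxy-6-(3-methylbutylidene)cyclohexa-2,4-dien-1-one; exocyclic geometry not fixed because the two forms interconvert by tautomerism | CC(C)CC=C1C(=O)C(C=O)=C(O)C(C=O)=C1O | intermediate
8 | cis-fused chroman: phenolic oxygen on C5 and C9′ on C4, both on the H-1 face of the former C4=C5 bond; cyclopropane and C1, C6, C7, C10 as in 6; C9′ and C4 as in 9 | CC(C)C[C@H]1c2c(O)c(C=O)c(O)c(C=O)c2O[C@]34[C@H]5[C@H](C5(C)C)CC[C@@H](C)[C@H]3CC[C@]14C | intermediate
9 | (−)-macrocarpal D: 2,4,6-trihydroxybenzene-1,3-dicarbaldehyde whose remaining ring carbon bears (9′R)-C9′H(CH2CH(CH3)2), bonded to quaternary C4 of (1R,4R,7R,10R)-guai-5-en-11-ol; C9′ on the H-1 face of the five-membered ring, 4-methyl opposite; H-1, H-10 and the 2-hydroxyprop-2-yl group on one face of the seven-membered ring | CC(C)C[C@@H](c1c(O)c(C=O)c(O)c(C=O)c1O)[C@@]1(C)CC[C@H]2C1=C[C@H](C(C)(C)O)CC[C@H]2C | target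

Total step count: 2
Longest linear sequence: 2 steps (1 to 4 to 9)

Steps most likely to fail (the route has only two steps, so both are ranked)

1. Step 2. Three processes may defeat it:
- The C5 cation may collapse onto the phenoxide oxygen faster than the C6–C11 bond cleaves, with too little re-ionisation under the buffered conditions.
- The vinylcyclopropane of 6 may isomerise under proton catalysis before it is alkylated.
- Face and C9′ selectivity may be incomplete.

The fallback is a two-stage sequence of known reaction types that sets out from 4 (with 5 and 6) and returns to the route at 9. The quinone methide would first be generated under near-neutral, non-ionising conditions (catalytic N,N′-dimethylethylenediamine, acetonitrile, 50 °C). There, concerted hetero-Diels–Alder capture by the alkene is the expected course and 6 is not exposed to acid, so chroman 8 would be isolated and purified, which also removes material of the wrong C9′ configuration. Its tertiary cyclopropylcarbinyl aryl ether would then be solvolysed with a Brønsted acid in aqueous medium (CF3CO2H in THF/H2O, or p-toluenesulfonic acid in aqueous acetone, rt to 40 °C). This is a cyclopropylcarbinyl-to-homoallyl solvolysis of the kind used in the Julia olefin synthesis; it should open C6–C11 and give 9 after capture of C11 by water. The fallback makes no compound outside the list (F0).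

2. Step 1. The degree of formylation may be uncontrolled (mono- and triformylation beside the wanted twofold reaction), and the polar, water-soluble, air-sensitive product may be lost during hydrolysis and isolation.

The fallback moves to a protected, organic-soluble series with known reactions, setting out from 1 and returning at 4. O-Methylation (dimethyl sulfate, K2CO3, acetone, reflux) would give 1,3,5-trimethoxybenzene F1. Twofold Rieche formylation (Cl2CHOCH3, TiCl4, CH2Cl2, 0 °C) would give 2,4,6-trimethoxybenzene-1,3-dicarbaldehyde F2; the third position is spared because two formyl groups deactivate and crowd the ring. Global demethylation with BBr3 (CH2Cl2, −78 °C to rt), helped by chelation of each methoxy group to a neighbouring formyl group, would then give 4.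

Further compounds
F0 | step 2 | none | none
F1 | step 1 | 1,3,5-trimethoxybenzene | COc1cc(OC)cc(OC)c1
F2 | step 1 | 2,4,6-trimethoxybenzene-1,3-dicarbaldehyde | COc1cc(OC)c(C=O)c(OC)c1C=O
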